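**Plan**

1. Locants follow the cyclodeca[b]furan-2-one core of the target: O1, C2(=O), C3(CH2OH), C3a, C4(O-methacryloyl), C5H2, C6(OH)(CH3), C7H2, C8(OAc), C9=C10(CH3), C11=C11a.
2. Retrosynthesis: the dienol lactone goes back to a 2,3-fused furan, the C4 ester to a C4 ketone, and the ring is then cut at C5–C6, the aldol bond of the β-hydroxy ketone C4(=O)–C5–C6(OH). The seco chain is cut at C10–C11 and at C8–C9.
3. Forward: a Feist–Benary furan (C2, C3, C3a, C4, C5, C11, C11a) and a (Z)-vinyl iodide (C6–C10) are joined at C10–C11 by Negishi coupling. The ten-membered ring is closed at C5–C6 by a samarium Reformatsky aldol, and singlet oxygen plus dehydration then turn the furan into the alkylidene butenolide.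
4. What makes the ring closure possible: the 1,3-relationship of the C4 oxygen and the C6 methyl carbinol (a methyl ketone acceptor), and two cis-locked units, the furan C3a=C11a bond and the Z C9=C10 alkene, which fold the chain.
5. Stereochemistry: C8 from Noyori transfer hydrogenation; Z C9=C10 from trans-hydroalumination/iodination; C6 from 1,3-anti induction by C8 in the ring closure; C4 from C6-hydroxyl-directed anti reduction; the C11=C11a geometry from the ring.

Key step: step 13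

Assumption: the (S,S)-configured ruthenium catalyst is taken to give the (S)-carbinol, as with other alkynyl ketones; its mirror image would be used otherwise.

**Route**

Step 1
Reactants: 1 ethyl 2-(2-methyl-1,3-dioxolan-2-yl)acetate
Product: 2 N-methoxy-N-methyl-2-(2-methyl-1,3-dioxolan-2-yl)acetamide
Conditions: MeNH(OMe)·HCl, iPrMgCl, THF, −20 °C to 0 °C
Reagents that add atoms: N,O-dimethylhydroxylamine hydrochloride, CNOC.Cl
Why: Aminolysis of the ester by the magnesium amide formed in the flask (Weinreb amide synthesis) is standard and leaves the ketal untouched.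

Step 2
Reactants: 2 N-methoxy-N-methyl-2-(2-methyl-1,3-dioxolan-2-yl)acetamide; 3 prop-1-yn-1-ylmagnesium bromide
Product: 4 1-(2-methyl-1,3-dioxolan-2-yl)pent-3-yn-2-one
Conditions: THF, 0 °C; aq. NH4Cl
Reagents that add atoms: none
Why: Weinreb ketone synthesis, in which the chelated tetrahedral adduct stops the addition at the alkynyl ketone.

Step 3
Reactants: 4 1-(2-methyl-1,3-dioxolan-2-yl)pent-3-yn-2-one
Product: 5 (2S)-1-(2-methyl-1,3-dioxolan-2-yl)pent-3-yn-2-ol
Conditions: Ru[(S,S)-TsDPEN](p-cymene) (1 mol %), iPrOH, rt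
Reagents that add atoms: none
Why: Noyori asymmetric transfer hydrogenation of an alkynyl ketone, in which the catalyst tells the alkynyl from the alkyl side and should set C8 as S without reducing the triple bond.

Step 4
Reactants: 5 (2S)-1-(2-methyl-1,3-dioxolan-2-yl)pent-3-yn-2-ol
Product: 7 (2S,3Z)-4-iodo-1-(2-methyl-1,3-dioxolan-2-yl)pent-3-en-2-ol, via cyclic alkenylalanate 6 (not isolated)
Conditions: NaAlH2(OCH2CH2OMe)2, THF, 0 °C to rt; then I2, −78 °C to 0 °C
Reagents that add atoms: iodine, II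
Why: Alkoxide-directed trans-hydroalumination of the propargylic alcohol puts aluminium on the distal carbon, and iodinolysis with retention gives the (Z)-3-iodoallylic alcohol, which fixes the Z geometry of C9=C10.

Step 5
Reactants: 7 (2S,3Z)-4-iodo-1-(2-methyl-1,3-dioxolan-2-yl)pent-3-en-2-ol
Product: 8 (2S,3Z)-4-iodo-1-(2-methyl-1,3-dioxolan-2-yl)pent-3-en-2-yl acetate
Conditions: Ac2O, pyridine, DMAP (cat.), CH2Cl2, 0 °C to rt
Reagents that add atoms: acetic anhydride, CC(=O)OC(C)=O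
Why: Standard DMAP-catalysed acylation installs the C8 acetate of the target early, where it also serves as the protecting group.

Step 6
Reactants: 9 pentane-2,4-dione; 10 1,3-dichloropropan-2-one
Product: 12 1-[4-(chloromethyl)-2-methylfuran-3-yl]ethan-1-one, via hydroxydihydrofuran 11 (not isolated)
Conditions: pyridine, CH2Cl2, 0 °C to rt; then TsOH·H2O (cat.), toluene, 60 °C
Reagents that add atoms: none
Why: Feist–Benary furan synthesis, in which aldol addition to the ketone carbonyl of 10, O-alkylation by the enol oxygen and acid dehydration should give the 2-methyl-3-acyl-4-(chloromethyl) pattern.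

Step 7
Reactants: 12 1-[4-(chloromethyl)-2-methylfuran-3-yl]ethan-1-one
Product: 13 1-[4-(hydroxymethyl)-2-methylfuran-3-yl]ethan-1-one
Conditions: H2O, CaCO3, 1,4-dioxane, 90 °C
Reagents that add atoms: water, O
Why: The 3-furylmethyl chloride ionises to a vinylogous oxocarbenium ion and should solvolyse in buffered aqueous dioxane (SN1 hydrolysis).

Step 8
Reactants: 13 1-[4-(hydroxymethyl)-2-methylfuran-3-yl]ethan-1-one
Product: 14 1-[4-({[tert-butyl(dimethyl)silyl]oxy}methyl)-2-methylfuran-3-yl]ethan-1-one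
Conditions: TBSCl, imidazole, DMF, rt
Reagents that add atoms: tert-butyldimethylsilyl chloride, CC(C)(C)[Si](C)(C)Cl
Why: Standard silylation of a primary alcohol, giving a group that lasts to the final step.

Step 9
Reactants: 14 1-[4-({[tert-butyl(dimethyl)silyl]oxy}methyl)-2-methylfuran-3-yl]ethan-1-one
Product: 15 1-[2-(bromomethyl)-4-({[tert-butyl(dimethyl)silyl]oxy}methyl)furan-3-yl]ethan-1-one
Conditions: NBS, AIBN (cat.), PhCF3, 80 °C
Reagents that add atoms: N-bromosuccinimide, O=C1CCC(=O)N1Br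
Why: Wohl–Ziegler bromination selects the furfuryl C–H bonds of the 2-methyl group, as known for 2-methyl-3-acylfurans, over the acetyl methyl group.

Step 10
Reactants: 15 1-[2-(bromomethyl)-4-({[tert-butyl(dimethyl)silyl]oxy}methyl)furan-3-yl]ethan-1-one; 8 (2S,3Z)-4-iodo-1-(2-methyl-1,3-dioxolan-2-yl)pent-3-en-2-yl acetate
Product: 17 (2S,3Z)-5-[3-acetyl-4-({[tert-butyl(dimethyl)silyl]oxy}methyl)furan-2-yl]-4-methyl-1-(2-methyl-1,3-dioxolan-2-yl)pent-3-en-2-yl acetate, via furfurylzinc bromide 16 (not isolated)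
Conditions: zinc dust, LiCl, THF, 0 °C; then 8, Pd(PPh3)4 (5 mol %), THF, rt
Reagents that add atoms: none
Why: Zinc insertion into the furfuryl bromide and sp3–sp2 Negishi coupling with the vinyl iodide form C10–C11 with retention of alkene geometry and tolerate ketone, acetate and ketal.

Step 11
Reactants: 17 (2S,3Z)-5-[3-acetyl-4-({[tert-butyl(dimethyl)silyl]oxy}methyl)furan-2-yl]-4-methyl-1-(2-methyl-1,3-dioxolan-2-yl)pent-3-en-2-yl acetate
Product: 19 (2S,3Z)-5-[3-(bromoacetyl)-4-({[tert-butyl(dimethyl)silyl]oxy}methyl)furan-2-yl]-4-methyl-1-(2-methyl-1,3-dioxolan-2-yl)pent-3-en-2-yl acetate, via trimethylsilyl enol ether 18 (not isolated)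
Conditions: TMSOTf, Et3N, CH2Cl2, 0 °C; then NBS, NaHCO3, THF, −78 °C
Reagents that add atoms: N-bromosuccinimide, O=C1CCC(=O)N1Br
Why: Soft enolisation silylates the only free ketone at its methyl group, and NBS should brominate the silyl enol ether much faster than the furan or the alkene (α-bromination of a ketone through its silyl enol ether).

Step 12
Reactants: 19 (2S,3Z)-5-[3-(bromoacetyl)-4-({[tert-butyl(dimethyl)silyl]oxy}methyl)furan-2-yl]-4-methyl-1-(2-methyl-1,3-dioxolan-2-yl)pent-3-en-2-yl acetate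
Product: 20 (2Z,4S)-1-[3-(bromoacetyl)-4-({[tert-butyl(dimethyl)silyl]oxy}methyl)furan-2-yl]-2-methyl-6-oxohept-2-en-4-yl acetate
Conditions: PPTS, acetone/H2O (10:1), 45 °C
Reagents that add atoms: water, O
Why: Mild acid hydrolysis of the dioxolane unveils the methyl ketone only now, so the two ketones never compete for enolisation, and bromo ketone, acetate and silyl ether should tolerate pyridinium tosylate.

Step 13
Reactants: 20 (2Z,4S)-1-[3-(bromoacetyl)-4-({[tert-butyl(dimethyl)silyl]oxy}methyl)furan-2-yl]-2-methyl-6-oxohept-2-en-4-yl acetate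
Product: 22 (6S,8S,9Z)-3-({[tert-butyl(dimethyl)silyl]oxy}methyl)-6-hydroxy-6,10-dimethyl-4-oxo-4,5,6,7,8,11-hexahydrocyclodeca[b]furan-8-yl acetate, via samarium enolate 21 (not isolated)
Conditions: SmI2 (2.2 equiv), THF, −78 °C, slow addition of 20 (final 0.003 M); AcOH/THF quench at −78 °C
Reagents that add atoms: none
Why: Two single-electron transfers from SmI2 cleave the C–Br bond and give the trivalent samarium enolate 21 regiospecifically at C5 under neutral conditions that spare the β-acetoxy ketone; the samarium then binds the C6 ketone and the enolate adds through a chair Zimmerman–Traxler array to form C5–C6. The closest known reaction type is the SmI2-mediated intramolecular Reformatsky (aldol) cyclisation of α-bromo ketones used for medium carbocycles. The ten-membered ring closes in a 10-(enolendo)-exo-trig mode, helped by the two cis-locked units (furan C3a=C11a and Z C9=C10) and by slow addition at high dilution. The new C6 stereocenter is controlled by the C8 acetoxy stereocenter: with the metal bridging the ketone and the acetate carbonyl, the enolate should attack the ketone face anti to the C8 substituent (1,3-anti induction), giving 6S. The step needs reduction of the bromo ketone ahead of the methyl ketone (secured by the large rate difference), ring closure ahead of oligomerisation (dilution and pre-folding) and a cold acidic quench before retro-aldol cleavage or acetyl migration.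

Step 14
Reactants: 22 (6S,8S,9Z)-3-({[tert-butyl(dimethyl)silyl]oxy}methyl)-6-hydroxy-6,10-dimethyl-4-oxo-4,5,6,7,8,11-hexahydrocyclodeca[b]furan-8-yl acetate
Product: 23 (4R,6R,8S,9Z)-3-({[tert-butyl(dimethyl)silyl]oxy}methyl)-4,6-dihydroxy-6,10-dimethyl-4,5,6,7,8,11-hexahydrocyclodeca[b]furan-8-yl acetate
Conditions: Me4NBH(OAc)3, MeCN/AcOH (1:1), −30 °C
Reagents that add atoms: none
Why: Evans–Saksena reduction, in which the C6 hydroxyl exchanges onto boron and delivers hydride intramolecularly through a chair six-membered transition state, should give the 4,6-anti diol (4R); the C6 descriptor changes only because of ligand priorities.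

Step 15
Reactants: 23 (4R,6R,8S,9Z)-3-({[tert-butyl(dimethyl)silyl]oxy}methyl)-4,6-dihydroxy-6,10-dimethyl-4,5,6,7,8,11-hexahydrocyclodeca[b]furan-8-yl acetate
Product: 24 (4R,6S,8S,9Z)-8-(acetyloxy)-3-({[tert-butyl(dimethyl)silyl]oxy}methyl)-6-hydroxy-6,10-dimethyl-4,5,6,7,8,11-hexahydrocyclodeca[b]furan-4-yl 2-methylprop-2-enoate
Conditions: methacrylic anhydride, Et3N, DMAP (cat.), CH2Cl2, 0 °C to rt
Reagents that add atoms: methacrylic anhydride, C=C(C)C(=O)OC(=O)C(C)=C
Why: DMAP-catalysed acylation distinguishes the secondary C4 hydroxyl from the tertiary C6 hydroxyl on steric grounds.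

Step 16
Reactants: 24 (4R,6S,8S,9Z)-8-(acetyloxy)-3-({[tert-butyl(dimethyl)silyl]oxy}methyl)-6-hydroxy-6,10-dimethyl-4,5,6,7,8,11-hexahydrocyclodeca[b]furan-4-yl 2-methylprop-2-enoate
Product: 26 (4R,6S,8S,9Z)-8-(acetyloxy)-3-({[tert-butyl(dimethyl)silyl]oxy}methyl)-6,11a-dihydroxy-6,10-dimethyl-2-oxo-2,4,5,6,7,8,11,11a-octahydrocyclodeca[b]furan-4-yl 2-methylprop-2-enoate (11a-epimers), via furan endoperoxide 25 (not isolated)
Conditions: O2, visible light, tetraphenylporphyrin (cat.), iPr2NEt, CH2Cl2, −78 °C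
Reagents that add atoms: oxygen, O=O
Why: Singlet oxygen adds [4+2] across the trialkylfuran faster than it reacts with the trisubstituted alkene, and base-induced Kornblum–DeLaMare cleavage removes the only bridgehead hydrogen (C2–H), which puts the carbonyl at C2 and the hydroxyl at C11a.

Step 17
Reactants: 26 (4R,6S,8S,9Z)-8-(acetyloxy)-3-({[tert-butyl(dimethyl)silyl]oxy}methyl)-6,11a-dihydroxy-6,10-dimethyl-2-oxo-2,4,5,6,7,8,11,11a-octahydrocyclodeca[b]furan-4-yl 2-methylprop-2-enoate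
Product: 28 (4R,6S,8S,9Z,11E)-8-(acetyloxy)-3-({[tert-butyl(dimethyl)silyl]oxy}methyl)-6-hydroxy-6,10-dimethyl-2-oxo-2,4,5,6,7,8-hexahydrocyclodeca[b]furan-4-yl 2-methylprop-2-enoate, via lactol acetate 27 (not isolated)
Conditions: Ac2O, pyridine, CH2Cl2, 0 °C to rt; then DBU, 0 °C
Reagents that add atoms: none
Why: Acetylation of the pseudo-acid hydroxyl and base-induced elimination toward the doubly allylic C11–H is a known dehydration of γ-hydroxybutenolides; the ten-membered ring is expected to admit only the geometry with C10 and C3a cis across C11=C11a (11E), and the tertiary hydroxyl should not be acetylated without DMAP.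

Step 18
Reactants: 28 (4R,6S,8S,9Z,11E)-8-(acetyloxy)-3-({[tert-butyl(dimethyl)silyl]oxy}methyl)-6-hydroxy-6,10-dimethyl-2-oxo-2,4,5,6,7,8-hexahydrocyclodeca[b]furan-4-yl 2-methylprop-2-enoate
Product: 29 (4R,6S,8S,9Z,11E)-8-(acetyloxy)-6-hydroxy-3-(hydroxymethyl)-6,10-dimethyl-2-oxo-2,4,5,6,7,8-hexahydrocyclodeca[b]furan-4-yl 2-methylprop-2-enoate (CNP0246543.1)
Conditions: HF·pyridine, pyridine/THF, 0 °C to rt
Reagents that add atoms: none
Why: Buffered fluoride cleaves the primary silyl ether under conditions that spare both esters, the tertiary alcohol and the dienol lactone.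

**Compound list**

1 | ethyl 2-(2-methyl-1,3-dioxolan-2-yl)acetate | CCOC(=O)CC1(C)OCCO1 | starting material
2 | N-methoxy-N-methyl-2-(2-methyl-1,3-dioxolan-2-yl)acetamide | CON(C)C(=O)CC1(C)OCCO1 | intermediate
3 | prop-1-yn-1-ylmagnesium bromide | CC#C[Mg]Br | starting material
4 | 1-(2-methyl-1,3-dioxolan-2-yl)pent-3-yn-2-one | CC#CC(=O)CC1(C)OCCO1 | intermediate
5 | (2S)-1-(2-methyl-1,3-dioxolan-2-yl)pent-3-yn-2-ol | CC#C[C@@H](O)CC1(C)OCCO1 | intermediate
6 | sodium cyclic alkenylalanate from 5 (aluminium bound to the alkoxide oxygen and to C4 of the pentenyl chain, two 2-methoxyethoxy ligands) | [Na+].COCCO[Al-]1(OCCOC)O[C@@H](CC2(C)OCCO2)C=C1C | intermediate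
7 | (2S,3Z)-4-iodo-1-(2-methyl-1,3-dioxolan-2-yl)pent-3-en-2-ol | C/C(I)=C/[C@@H](O)CC1(C)OCCO1 | intermediate
8 | (2S,3Z)-4-iodo-1-(2-methyl-1,3-dioxolan-2-yl)pent-3-en-2-yl acetate | C/C(I)=C/[C@@H](OC(C)=O)CC1(C)OCCO1 | intermediate
9 | pentane-2,4-dione | CC(=O)CC(C)=O | starting material
10 | 1,3-dichloropropan-2-one | ClCC(=O)CCl | starting material
11 | 1-[4-(chloromethyl)-4-hydroxy-2-methyl-4,5-dihydrofuran-3-yl]ethan-1-one (racemic) | CC(=O)C1=C(C)OCC1(O)CCl | intermediate
12 | 1-[4-(chloromethyl)-2-methylfuran-3-yl]ethan-1-one | CC(=O)c1c(C)occ1CCl | intermediate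
13 | 1-[4-(hydroxymethyl)-2-methylfuran-3-yl]ethan-1-one | CC(=O)c1c(C)occ1CO | intermediate
14 | 1-[4-({[tert-butyl(dimethyl)silyl]oxy}methyl)-2-methylfuran-3-yl]ethan-1-one | CC(=O)c1c(C)occ1CO[Si](C)(C)C(C)(C)C | intermediate
15 | 1-[2-(bromomethyl)-4-({[tert-butyl(dimethyl)silyl]oxy}methyl)furan-3-yl]ethan-1-one | CC(=O)c1c(CBr)occ1CO[Si](C)(C)C(C)(C)C | intermediate
16 | {[3-acetyl-4-({[tert-butyl(dimethyl)silyl]oxy}methyl)furan-2-yl]methyl}zinc bromide | CC(=O)c1c(C[Zn]Br)occ1CO[Si](C)(C)C(C)(C)C | intermediate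
17 | (2S,3Z)-5-[3-acetyl-4-({[tert-butyl(dimethyl)silyl]oxy}methyl)furan-2-yl]-4-methyl-1-(2-methyl-1,3-dioxolan-2-yl)pent-3-en-2-yl acetate | CC(=O)c1c(C/C(C)=C\[C@@H](OC(C)=O)CC2(C)OCCO2)occ1CO[Si](C)(C)C(C)(C)C | intermediate
18 | trimethylsilyl enol ether of 17 (furan-3-yl 1-[(trimethylsilyl)oxy]ethenyl group) | C=C(O[Si](C)(C)C)c1c(C/C(C)=C\[C@@H](OC(C)=O)CC2(C)OCCO2)occ1CO[Si](C)(C)C(C)(C)C | intermediate
19 | (2S,3Z)-5-[3-(bromoacetyl)-4-({[tert-butyl(dimethyl)silyl]oxy}methyl)furan-2-yl]-4-methyl-1-(2-methyl-1,3-dioxolan-2-yl)pent-3-en-2-yl acetate | O=C(CBr)c1c(C/C(C)=C\[C@@H](OC(C)=O)CC2(C)OCCO2)occ1CO[Si](C)(C)C(C)(C)C | intermediate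
20 | (2Z,4S)-1-[3-(bromoacetyl)-4-({[tert-butyl(dimethyl)silyl]oxy}methyl)furan-2-yl]-2-methyl-6-oxohept-2-en-4-yl acetate | CC(=O)C[C@H](OC(C)=O)/C=C(C)\Cc1occ(CO[Si](C)(C)C(C)(C)C)c1C(=O)CBr | intermediate
21 | diiodosamarium enolate of 20 (O-bound at the former bromoacetyl group) | CC(=O)C[C@H](OC(C)=O)/C=C(C)\Cc1occ(CO[Si](C)(C)C(C)(C)C)c1C(=C)O[Sm](I)I | intermediate
22 | (6S,8S,9Z)-3-({[tert-butyl(dimethyl)silyl]oxy}methyl)-6-hydroxy-6,10-dimethyl-4-oxo-4,5,6,7,8,11-hexahydrocyclodeca[b]furan-8-yl acetate | O=C1C[C@@](C)(O)C[C@H](OC(C)=O)/C=C(C)\Cc2occ(CO[Si](C)(C)C(C)(C)C)c21 | intermediate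
23 | (4R,6R,8S,9Z)-3-({[tert-butyl(dimethyl)silyl]oxy}methyl)-4,6-dihydroxy-6,10-dimethyl-4,5,6,7,8,11-hexahydrocyclodeca[b]furan-8-yl acetate | O[C@@H]1C[C@@](C)(O)C[C@H](OC(C)=O)/C=C(C)\Cc2occ(CO[Si](C)(C)C(C)(C)C)c21 | intermediate
24 | (4R,6S,8S,9Z)-8-(acetyloxy)-3-({[tert-butyl(dimethyl)silyl]oxy}methyl)-6-hydroxy-6,10-dimethyl-4,5,6,7,8,11-hexahydrocyclodeca[b]furan-4-yl 2-methylprop-2-enoate | C=C(C)C(=O)O[C@@H]1C[C@@](C)(O)C[C@H](OC(C)=O)/C=C(C)\Cc2occ(CO[Si](C)(C)C(C)(C)C)c21 | intermediate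
25 | 2,11a-epidioxy adduct (furan endoperoxide) of 24, bridgehead configuration undefined | C=C(C)C(=O)O[C@@H]1C[C@@](C)(O)C[C@H](OC(C)=O)/C=C(C)\CC23OOC(O2)C(CO[Si](C)(C)C(C)(C)C)=C13 | intermediate
26 | (4R,6S,8S,9Z)-8-(acetyloxy)-3-({[tert-butyl(dimethyl)silyl]oxy}methyl)-6,11a-dihydroxy-6,10-dimethyl-2-oxo-2,4,5,6,7,8,11,11a-octahydrocyclodeca[b]furan-4-yl 2-methylprop-2-enoate (11a-epimers) | C=C(C)C(=O)O[C@@H]1C[C@@](C)(O)C[C@H](OC(C)=O)/C=C(C)\CC2(O)OC(=O)C(CO[Si](C)(C)C(C)(C)C)=C12 | intermediate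
27 | 11a-O-acetyl derivative of 26 (11a-epimers) | C=C(C)C(=O)O[C@@H]1C[C@@](C)(O)C[C@H](OC(C)=O)/C=C(C)\CC2(OC(C)=O)OC(=O)C(CO[Si](C)(C)C(C)(C)C)=C12 | intermediate
28 | (4R,6S,8S,9Z,11E)-8-(acetyloxy)-3-({[tert-butyl(dimethyl)silyl]oxy}methyl)-6-hydroxy-6,10-dimethyl-2-oxo-2,4,5,6,7,8-hexahydrocyclodeca[b]furan-4-yl 2-methylprop-2-enoate | C=C(C)C(=O)O[C@@H]1C[C@@](C)(O)C[C@H](OC(C)=O)/C=C(C)\C=C2\OC(=O)C(CO[Si](C)(C)C(C)(C)C)=C21 | intermediate
29 | (4R,6S,8S,9Z,11E)-8-(acetyloxy)-6-hydroxy-3-(hydroxymethyl)-6,10-dimethyl-2-oxo-2,4,5,6,7,8-hexahydrocyclodeca[b]furan-4-yl 2-methylprop-2-enoate (CNP0246543.1) | C=C(C)C(=O)O[C@@H]1C[C@@](C)(O)C[C@H](OC(C)=O)/C=C(C)\C=C2\OC(=O)C(CO)=C21 | target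

**Step count and risks**

Total step count: 18. Longest linear sequence: 14 steps (steps 1–5 and 10–18).

Steps most likely to fail:

1. Step 13. Intermolecular aldol oligomerisation and premature protonation of the enolate may outrun the ten-membered ring closure, and the enolate may attack the wrong face of the methyl ketone. The fallback sets out from 17 and comes back at 22. Compound 17 is converted into enol ether 18 as in step 11 but is not brominated. Slow addition of 18 to TMSOTf and 2,6-di-tert-butyl-4-methylpyridine in CH2Cl2 at −78 °C opens the dioxolane to an oxocarbenium ion, which the enol ether captures through an open transition state (Mukaiyama-type acetal aldol). After aqueous work-up this gives (6S,8S,9Z)-3-({[tert-butyl(dimethyl)silyl]oxy}methyl)-6-(2-hydroxyethoxy)-6,10-dimethyl-4-oxo-4,5,6,7,8,11-hexahydrocyclodeca[b]furan-8-yl acetate F1. Iodine, PPh3 and imidazole convert it into the corresponding 6-(2-iodoethoxy) ketone F2. Zinc dust with NH4Cl in ethanol at 50 °C then fragments the 2-iodoethyl ether reductively, with loss of ethene, and delivers 22.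

2. Step 17. The free C6 hydroxyl may capture the lactol carbon C11a transannularly (bridged ketal) or be acetylated, in competition with the elimination. The fallback sets out from 24 and comes back at 29. TESOTf and 2,6-lutidine in CH2Cl2 at −78 °C give (4R,6S,8S,9Z)-8-(acetyloxy)-3-({[tert-butyl(dimethyl)silyl]oxy}methyl)-6,10-dimethyl-6-[(triethylsilyl)oxy]-4,5,6,7,8,11-hexahydrocyclodeca[b]furan-4-yl 2-methylprop-2-enoate F3. Photooxygenation as in step 16 gives the 11a-hydroxy-2-oxo lactol of this silyl ether F4. Ac2O/pyridine and then DBU give the 6-O-triethylsilyl ether of 28 F5. HF·pyridine removes both silyl groups and gives 29.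

3. Step 14. The ring conformation may override the intramolecular hydride delivery, so that the 4,6-syn diol forms. The fallback sets out from 22 and comes back at 24. Chelation-controlled reduction (Et2BOMe, NaBH4, THF/MeOH, −78 °C; Narasaka–Prasad) gives (4S,6R,8S,9Z)-3-({[tert-butyl(dimethyl)silyl]oxy}methyl)-4,6-dihydroxy-6,10-dimethyl-4,5,6,7,8,11-hexahydrocyclodeca[b]furan-8-yl acetate F6. Mitsunobu esterification with methacrylic acid (PPh3, DIAD, THF, 0 °C) inverts C4 and installs the ester in one operation, arriving at 24.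

Further compounds
F1 | step 13 | (6S,8S,9Z)-3-({[tert-butyl(dimethyl)silyl]oxy}methyl)-6-(2-hydroxyethoxy)-6,10-dimethyl-4-oxo-4,5,6,7,8,11-hexahydrocyclodeca[b]furan-8-yl acetate | O=C1C[C@@](C)(OCCO)C[C@H](OC(C)=O)/C=C(C)\Cc2occ(CO[Si](C)(C)C(C)(C)C)c21
F2 | step 13 | (6S,8S,9Z)-3-({[tert-butyl(dimethyl)silyl]oxy}methyl)-6-(2-iodoethoxy)-6,10-dimethyl-4-oxo-4,5,6,7,8,11-hexahydrocyclodeca[b]furan-8-yl acetate | O=C1C[C@@](C)(OCCI)C[C@H](OC(C)=O)/C=C(C)\Cc2occ(CO[Si](C)(C)C(C)(C)C)c21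
F3 | step 17 | (4R,6S,8S,9Z)-8-(acetyloxy)-3-({[tert-butyl(dimethyl)silyl]oxy}methyl)-6,10-dimethyl-6-[(triethylsilyl)oxy]-4,5,6,7,8,11-hexahydrocyclodeca[b]furan-4-yl 2-methylprop-2-enoate | C=C(C)C(=O)O[C@@H]1C[C@@](C)(O[Si](CC)(CC)CC)C[C@H](OC(C)=O)/C=C(C)\Cc2occ(CO[Si](C)(C)C(C)(C)C)c21
F4 | step 17 | (4R,6S,8S,9Z)-8-(acetyloxy)-3-({[tert-butyl(dimethyl)silyl]oxy}methyl)-11a-hydroxy-6,10-dimethyl-2-oxo-6-[(triethylsilyl)oxy]-2,4,5,6,7,8,11,11a-octahydrocyclodeca[b]furan-4-yl 2-methylprop-2-enoate (11a-epimers) | C=C(C)C(=O)O[C@@H]1C[C@@](C)(O[Si](CC)(CC)CC)C[C@H](OC(C)=O)/C=C(C)\CC2(O)OC(=O)C(CO[Si](C)(C)C(C)(C)C)=C12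
F5 | step 17 | (4R,6S,8S,9Z,11E)-8-(acetyloxy)-3-({[tert-butyl(dimethyl)silyl]oxy}methyl)-6,10-dimethyl-2-oxo-6-[(triethylsilyl)oxy]-2,4,5,6,7,8-hexahydrocyclodeca[b]furan-4-yl 2-methylprop-2-enoate | C=C(C)C(=O)O[C@@H]1C[C@@](C)(O[Si](CC)(CC)CC)C[C@H](OC(C)=O)/C=C(C)\C=C2\OC(=O)C(CO[Si](C)(C)C(C)(C)C)=C21
F6 | step 14 | (4S,6R,8S,9Z)-3-({[tert-butyl(dimethyl)silyl]oxy}methyl)-4,6-dihydroxy-6,10-dimethyl-4,5,6,7,8,11-hexahydrocyclodeca[b]furan-8-yl acetate | O[C@H]1C[C@@](C)(O)C[C@H](OC(C)=O)/C=C(C)\Cc2occ(CO[Si](C)(C)C(C)(C)C)c21
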